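**Retrosynthetic overview**

1. The target is a 6-hydroxy-7-methoxycoumarin (unprimed locants) joined through the oxygen on C3 to C7' of a second coumarin (primed locants). The strategy rests on the primed benzo ring (C4a'-C5'-C6'-C7'-C8'-C8a'): its ether oxygen on C7' and the ring oxygen O1' on C8a' are meta across C8', a resorcinol monoether pattern, which is what a vinylketene/ynol ether benzannulation delivers.
2. Last disconnections: the benzyl group on the C6 oxygen, then the primed pyranone (C4a'-C4', C3'=C4', O1'-C2'), made by ortho-formylation at C4a' and Wittig olefination/lactonisation.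
3. Key disconnection: the primed benzene ring at C8a'-C8', C6'-C7' and C4a'-C8a', back to cyclobut-2-en-1-one and the coumarin-3-yl ethynyl ether.
4. The ynol ether comes from the 3-hydroxycoumarin by O-vinylation, bromination/dehydrobromination and a second dehydrobromination. The 3-hydroxycoumarin comes from 4-(benzyloxy)-3-methoxyphenol by formylation, N-acetylglycine condensation and hydrolysis. Cyclobutenone comes from 3-oxocyclobutane-1-carboxylic acid.
5. Order of ring formation: unprimed pyranone (step 2), primed benzene ring (step 9), primed pyranone (step 11).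

Key step: step 9

Remark: compound 5 is the enol of a 2,3-dioxochroman and is assumed to react at oxygen like an acidic phenol.

**Route**

Step 1
Reactants: 1 4-(benzyloxy)-3-methoxyphenol
Product: 2 5-(benzyloxy)-2-hydroxy-4-methoxybenzaldehyde
Conditions: MgCl2, Et3N, (CH2O)n, MeCN, reflux
Reagents that add atoms: paraformaldehyde, counted as formaldehyde C=O
Why: Magnesium-mediated ortho-formylation (Casnati–Skattebøl type), in which the magnesium phenoxide delivers formaldehyde only ortho to the hydroxyl and the ortho carbon para to the methoxy group is the unhindered one, so hydroxymethylation and hydride transfer to a second formaldehyde should give 2.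

Step 2
Reactants: 2 5-(benzyloxy)-2-hydroxy-4-methoxybenzaldehyde; 3 N-acetylglycine
Product: 4 N-[6-(benzyloxy)-7-methoxy-2-oxo-2H-chromen-3-yl]acetamide
Conditions: NaOAc, Ac2O, 115 °C
Reagents that add atoms: none
Why: Erlenmeyer–Plöchl (Perkin-type) condensation, in which the anhydride-activated glycine methylene condenses with the aldehyde and the ortho oxygen closes the lactone, the standard entry to 3-acetamidocoumarins from salicylaldehydes.

Step 3
Reactants: 4 N-[6-(benzyloxy)-7-methoxy-2-oxo-2H-chromen-3-yl]acetamide
Product: 5 6-(benzyloxy)-3-hydroxy-7-methoxy-2H-chromen-2-one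
Conditions: 3 M aq. HCl, 1,4-dioxane, 90 °C
Reagents that add atoms: water O
Why: Acid hydrolysis of the enamide (protonation at C4, addition of water at C3, loss of nitrogen as ammonium chloride and of the acetyl group as acetic acid) leaves the 3-oxo lactone in its conjugated enol form, and the benzyl aryl ether is expected to tolerate hot dilute aqueous acid for the time needed.

Step 4
Reactants: 5 6-(benzyloxy)-3-hydroxy-7-methoxy-2H-chromen-2-one
Product: 6 6-(benzyloxy)-3-(ethenyloxy)-7-methoxy-2H-chromen-2-one
Conditions: 2,4,6-trivinylcyclotriboroxane·pyridine, Cu(OAc)2, pyridine, 4 Å molecular sieves, CH2Cl2, O2 (1 atm), rt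
Reagents that add atoms: 2,4,6-trivinylcyclotriboroxane–pyridine complex C=CB1OB(C=C)OB(C=C)O1.c1ccncc1
Why: Chan–Lam oxidative coupling, in which the vinyl group passes from boron to divalent copper, the acidic enol oxygen binds the metal and C–O reductive elimination follows with O2 as terminal oxidant, as established for the O-vinylation of phenols.

Step 5
Reactants: 6 6-(benzyloxy)-3-(ethenyloxy)-7-methoxy-2H-chromen-2-one
Product: 8 6-(benzyloxy)-3-{[(Z)-2-bromoethenyl]oxy}-7-methoxy-2H-chromen-2-one, via dibromoethyl ether 7 (not isolated)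
Conditions: Br2 (1.0 equiv), CH2Cl2, −78 °C; then Et3N, −78 °C to rt
Reagents that add atoms: bromine BrBr
Why: Bromine should add to the electron-rich vinyl ether much faster than to the lactone-deactivated C3=C4 bond or the arene, and the amine then removes HBr from the alpha-bromo ether (oxygen-activated bromide and the CHBr proton), the classical preparation of 2-bromovinyl ethers, in which the Z isomer normally predominates.

Step 6
Reactants: 8 6-(benzyloxy)-3-{[(Z)-2-bromoethenyl]oxy}-7-methoxy-2H-chromen-2-one
Product: 10 6-(benzyloxy)-3-(ethynyloxy)-7-methoxy-2H-chromen-2-one, via potassium alkynide 9 (not isolated)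
Conditions: KN(SiMe3)2 (2.2 equiv), THF, −78 to −40 °C; then sat. aq. NH4Cl, −78 °C
Reagents that add atoms: none
Why: Base-induced anti dehydrobromination of a 2-bromovinyl ether is the classical alkynyl ether synthesis; in Z-8 the hydrogen on the oxygen-bearing carbon is anti to bromine, the hindered amide should not add to the lactone, the second equivalent holds the product as alkynide 9, and a cold near-neutral quench avoids acid hydration of the ynol ether.

Step 7
Reactants: 11 3-oxocyclobutane-1-carboxylic acid
Product: 12 3-bromocyclobutan-1-one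
Conditions: HgO, Br2, MgSO4, CH2Cl2, reflux
Reagents that add atoms: bromine BrBr
Why: Hunsdiecker bromodecarboxylation in the Cristol–Firth form, a radical chain in which the carboxyl radical loses CO2 and the 3-oxocyclobutyl radical takes up bromine, an established procedure for this acid.

Step 8
Reactants: 12 3-bromocyclobutan-1-one
Product: 13 cyclobut-2-en-1-one
Conditions: n-Bu3N, rt; product distilled at reduced pressure into a −78 °C trap and kept cold in toluene
Reagents that add atoms: none
Why: E1cB dehydrobromination, in which the ketone acidifies the alpha hydrogens and the beta bromide leaves, with the volatile enone distilled away from the ammonium salt before it can polymerise.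

Step 9
Reactants: 10 6-(benzyloxy)-3-(ethynyloxy)-7-methoxy-2H-chromen-2-one; 13 cyclobut-2-en-1-one
Product: 18 6-(benzyloxy)-3-(3-hydroxyphenoxy)-7-methoxy-2H-chromen-2-one, via vinylketene 14 (not isolated), via vinylcyclobutenone 15 (not isolated), via dienylketene 16 (not isolated), via cyclohexadienone 17 (not isolated)
Conditions: 13 (2 equiv, added in portions), toluene, 80 °C, sealed tube
Reagents that add atoms: none
Why: Heating opens 13 by a four-electron electrocyclic reaction to vinylketene 14, and the electron-rich CH terminus of ynol ether 10 attacks the ketene carbonyl carbon in a [2+2] cycloaddition that forms C8a'-C8' and C6'-C7' and gives 4-vinylcyclobutenone 15. A second four-electron opening of 15 leads to dienylketene 16, whose thermal disrotatory six-electron electrocyclisation forms C4a'-C8a' and closes the primed six-membered carbocycle as dienone 17, which tautomerises to phenol 18. The closest known reaction type is the Danheiser benzannulation of cyclobutenones with alkoxy- and siloxyalkynes; 10 differs only in that its oxygen carries an enol (aryl-type) carbon. No stereocenter is set, since the single stereocenter of 15 is lost when that ring opens. The selectivity needed is regiochemical, the meta placing of the ether oxygen and the new hydroxyl, and it follows from the polarisation of the ynol ether, which makes the terminal carbon and not the oxygen-bearing carbon the partner of the ketene carbonyl. The oxygen substituent of 10 has no sp3 C–H beta to oxygen, so retro-ene loss of ketene (which would require a ring alkyne) is not available, and the lactone-conjugated C3=C4 bond is too electron-poor to compete as ketenophile.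

Step 10
Reactants: 18 6-(benzyloxy)-3-(3-hydroxyphenoxy)-7-methoxy-2H-chromen-2-one
Product: 19 4-{[6-(benzyloxy)-7-methoxy-2-oxo-2H-chromen-3-yl]oxy}-2-hydroxybenzaldehyde
Conditions: MgCl2, Et3N, (CH2O)n, MeCN, reflux
Reagents that add atoms: paraformaldehyde, counted as formaldehyde C=O
Why: Magnesium-mediated ortho-formylation acts only on the ring that carries the free phenol, and of its two ortho carbons C4a' (para to the diaryl ether oxygen) is open while C8' is flanked by both oxygens, so the aldehyde should enter at C4a'.

Step 11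
Reactants: 19 4-{[6-(benzyloxy)-7-methoxy-2-oxo-2H-chromen-3-yl]oxy}-2-hydroxybenzaldehyde; 20 ethyl (triphenylphosphoranylidene)acetate
Product: 22 6-(benzyloxy)-7-methoxy-3-[(2-oxo-2H-chromen-7-yl)oxy]-2H-chromen-2-one, via hydroxycinnamate ester 21 (not isolated)
Conditions: PhNEt2, reflux (about 215 °C)
Reagents that add atoms: none
Why: Wittig olefination with the stabilised ylide followed by thermal E/Z equilibration and lactonisation of the Z-cinnamate onto the ortho phenol, a standard one-flask route from salicylaldehydes to 3,4-unsubstituted coumarins, closes the primed pyranone.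

Step 12
Reactants: 22 6-(benzyloxy)-7-methoxy-3-[(2-oxo-2H-chromen-7-yl)oxy]-2H-chromen-2-one
Product: 23 6-hydroxy-7-methoxy-3-[(2-oxo-2H-chromen-7-yl)oxy]-2H-chromen-2-one
Conditions: BCl3, C6HMe5, CH2Cl2, −78 °C; then MeOH, aq. NaHCO3
Reagents that add atoms: none
Why: Lewis acid debenzylation, in which BCl3 ionises the benzylic C–O bond at low temperature and pentamethylbenzene traps the benzyl cation, should spare the aryl methyl ether, the diaryl ether and both lactones, including the C3'=C4' bond that hydrogenolysis could reduce.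

**Compound list**

1 | 4-(benzyloxy)-3-methoxyphenol | COc1cc(O)ccc1OCc1ccccc1 | starting material
2 | 5-(benzyloxy)-2-hydroxy-4-methoxybenzaldehyde | COc1cc(O)c(C=O)cc1OCc1ccccc1 | intermediate
3 | N-acetylglycine | CC(=O)NCC(=O)O | starting material
4 | N-[6-(benzyloxy)-7-methoxy-2-oxo-2H-chromen-3-yl]acetamide | COc1cc2oc(=O)c(NC(C)=O)cc2cc1OCc1ccccc1 | intermediate
5 | 6-(benzyloxy)-3-hydroxy-7-methoxy-2H-chromen-2-one | COc1cc2oc(=O)c(O)cc2cc1OCc1ccccc1 | intermediate
6 | 6-(benzyloxy)-3-(ethenyloxy)-7-methoxy-2H-chromen-2-one | C=COc1cc2cc(OCc3ccccc3)c(OC)cc2oc1=O | intermediate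
7 | 6-(benzyloxy)-3-(1,2-dibromoethoxy)-7-methoxy-2H-chromen-2-one (racemic) | BrCC(Br)Oc1cc2cc(OCc3ccccc3)c(OC)cc2oc1=O | intermediate
8 | 6-(benzyloxy)-3-{[(Z)-2-bromoethenyl]oxy}-7-methoxy-2H-chromen-2-one | Br/C=C\Oc1cc2cc(OCc3ccccc3)c(OC)cc2oc1=O | intermediate
9 | potassium 2-{[6-(benzyloxy)-7-methoxy-2-oxo-2H-chromen-3-yl]oxy}ethyn-1-ide | [K+].[C-]#COc1cc2cc(OCc3ccccc3)c(OC)cc2oc1=O | intermediate
10 | 6-(benzyloxy)-3-(ethynyloxy)-7-methoxy-2H-chromen-2-one | C#COc1cc2cc(OCc3ccccc3)c(OC)cc2oc1=O | intermediate
11 | 3-oxocyclobutane-1-carboxylic acid | O=C1CC(C(=O)O)C1 | starting material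
12 | 3-bromocyclobutan-1-one | O=C1CC(Br)C1 | intermediate
13 | cyclobut-2-en-1-one | O=C1CC=C1 | intermediate
14 | buta-1,3-dien-1-one (vinylketene) | C=CC=C=O | intermediate
15 | 6-(benzyloxy)-3-[(4-ethenyl-3-oxocyclobut-1-en-1-yl)oxy]-7-methoxy-2H-chromen-2-one (racemic) | C=CC1C(=O)C=C1Oc1cc2cc(OCc3ccccc3)c(OC)cc2oc1=O | intermediate
16 | 6-(benzyloxy)-7-methoxy-3-{[(3E)-1-oxohexa-1,3,5-trien-3-yl]oxy}-2H-chromen-2-one | C=C/C=C(\C=C=O)Oc1cc2cc(OCc3ccccc3)c(OC)cc2oc1=O | intermediate
17 | 6-(benzyloxy)-7-methoxy-3-[(3-oxocyclohexa-1,5-dien-1-yl)oxy]-2H-chromen-2-one | O=C1CC=CC(Oc2cc3cc(OCc4ccccc4)c(OC)cc3oc2=O)=C1 | intermediate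
18 | 6-(benzyloxy)-3-(3-hydroxyphenoxy)-7-methoxy-2H-chromen-2-one | COc1cc2oc(=O)c(Oc3cccc(O)c3)cc2cc1OCc1ccccc1 | intermediate
19 | 4-{[6-(benzyloxy)-7-methoxy-2-oxo-2H-chromen-3-yl]oxy}-2-hydroxybenzaldehyde | COc1cc2oc(=O)c(Oc3ccc(C=O)c(O)c3)cc2cc1OCc1ccccc1 | intermediate
20 | ethyl (triphenylphosphoranylidene)acetate | CCOC(=O)C=P(c1ccccc1)(c1ccccc1)c1ccccc1 | starting material
21 | ethyl 3-(4-{[6-(benzyloxy)-7-methoxy-2-oxo-2H-chromen-3-yl]oxy}-2-hydroxyphenyl)prop-2-enoate (E/Z mixture) | CCOC(=O)C=Cc1ccc(Oc2cc3cc(OCc4ccccc4)c(OC)cc3oc2=O)cc1O | intermediate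
22 | 6-(benzyloxy)-7-methoxy-3-[(2-oxo-2H-chromen-7-yl)oxy]-2H-chromen-2-one | COc1cc2oc(=O)c(Oc3ccc4ccc(=O)oc4c3)cc2cc1OCc1ccccc1 | intermediate
23 | 6-hydroxy-7-methoxy-3-[(2-oxo-2H-chromen-7-yl)oxy]-2H-chromen-2-one | COc1cc2oc(=O)c(Oc3ccc4ccc(=O)oc4c3)cc2cc1O | target

**Step count and risks**

Total step count: 12. Longest linear sequence: 10 steps (steps 1 to 6 and 9 to 12).

Steps most likely to fail:

1. Step 9. The oxygen lone pair of 10 is shared with the coumarin enone, so the ynol ether may add to vinylketene 14 more slowly than 14 dimerises or polymerises. The ynol ether may also oligomerise at 80 °C, and the new phenol may be acylated by a second molecule of 14. Fallback, with the primed benzene ring bought instead of made: set out from aldehyde 2 and condense it under Perkin conditions (Ac2O, Et3N, 120 °C) with commercial (3-hydroxyphenoxy)acetic acid. The phenol is acetylated in the medium, so this should give 3-{[6-(benzyloxy)-7-methoxy-2-oxo-2H-chromen-3-yl]oxy}phenyl acetate F1. Methanolysis of the aryl acetate (K2CO3, MeOH, 0 °C) returns to the route at phenol 18.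

2. Step 6. The amide base or alkynide 9 may add to the lactone carbonyl, any E isomer of 8 may eliminate only slowly (syn elimination), and the terminal ynol ether may hydrate or oligomerise during isolation. Fallback by a base-mild aldehyde-to-alkyne conversion: set out from 5 and alkylate it with 2-bromo-1,1-diethoxyethane (K2CO3, KI, DMF, 90 °C) to 6-(benzyloxy)-3-(2,2-diethoxyethoxy)-7-methoxy-2H-chromen-2-one F2. Hydrolysis (1 M aq. HCl, acetone, 50 °C) gives {[6-(benzyloxy)-7-methoxy-2-oxo-2H-chromen-3-yl]oxy}acetaldehyde F3. Treatment with nonafluorobutane-1-sulfonyl fluoride and the phosphazene base tert-butylimino-tri(pyrrolidino)phosphorane (DMF, 0 °C to rt) should form 2-{[6-(benzyloxy)-7-methoxy-2-oxo-2H-chromen-3-yl]oxy}ethenyl nonafluorobutane-1-sulfonate F4, which the same base eliminates in the flask. This returns to the route at ynol ether 10.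

3. Step 4. The 3-oxido-2-oxo unit of 5 may bind copper as a stable chelate, so that vinyl transfer from boron stalls and the enol is consumed by oxidative side reactions. Fallback by alkylation and elimination: set out from 5 and alkylate it with excess 1,2-dibromoethane (K2CO3, DMF, 60 °C) to 6-(benzyloxy)-3-(2-bromoethoxy)-7-methoxy-2H-chromen-2-one F5. E2 dehydrobromination (KOtBu, THF, 0 °C) returns to the route at vinyl ether 6.

**Further compounds**

F1 | step 9 | 3-{[6-(benzyloxy)-7-methoxy-2-oxo-2H-chromen-3-yl]oxy}phenyl acetate | COc1cc2oc(=O)c(Oc3cccc(OC(C)=O)c3)cc2cc1OCc1ccccc1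
F2 | step 6 | 6-(benzyloxy)-3-(2,2-diethoxyethoxy)-7-methoxy-2H-chromen-2-one | CCOC(COc1cc2cc(OCc3ccccc3)c(OC)cc2oc1=O)OCC
F3 | step 6 | {[6-(benzyloxy)-7-methoxy-2-oxo-2H-chromen-3-yl]oxy}acetaldehyde | O=CCOc1cc2cc(OCc3ccccc3)c(OC)cc2oc1=O
F4 | step 6 | 2-{[6-(benzyloxy)-7-methoxy-2-oxo-2H-chromen-3-yl]oxy}ethenyl nonafluorobutane-1-sulfonate (E/Z mixture) | O=S(=O)(OC=COc1cc2cc(OCc3ccccc3)c(OC)cc2oc1=O)C(F)(F)C(F)(F)C(F)(F)C(F)(F)F
F5 | step 4 | 6-(benzyloxy)-3-(2-bromoethoxy)-7-methoxy-2H-chromen-2-one | BrCCOc1cc2cc(OCc3ccccc3)c(OC)cc2oc1=O
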